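## Retrosynthetic overview

1. Aspergichromone B ⇐ fluoride desilylation ⇐ methyl α-hydroxy ester 32 ⇐ 1-methoxyvinyl addition from the convex face, then ozonolysis ⇐ pentacyclic dione 30.
2. 30 ⇐ aryl ester 29 by a Pd(0)-catalysed acyl-transfer [3+2] annulation: C(acyl)–O insertion, exo-acylpalladation of the strained alkene, chromone C2–H palladation, C–C reductive elimination. This closes the cyclopentene ring (future carbinol carbon, chromone C3, chromone C2 and the two former alkene carbons).
3. Enabling feature: the free phenol of the 2,6-dihydroxyphenyl ring on the bridgehead lies over the exo face of the alkene carbon next to that bridgehead. As its chromone-3-carboxylate it is tether, regiochemical director and internal base, and is released as the phenol of the target. The chromone C2–H ortho to the acyl group and the strain of the 7-oxabenzonorbornadiene alkene complete the design.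
4. 29 ⇐ chromone-3-carboxylic acid 27 (from 3,5-dihydroxybenzyl alcohol by ortho-metalation and Vilsmeier–Haack annulation) + oxabenzonorbornadiene 18. 18 ⇐ silicon-tethered intramolecular aryne–furan Diels–Alder reaction; the silylene tether stays on as protecting group; resolution as camphanate.
5. Ring order: chromone pyranone (step 15) and oxabicycle (step 7) first, cyclopentene last (step 19). Stereochemistry: bridgeheads by resolution, the two ring-fusion carbons by exo addition in step 19, the carbinol by convex-face addition in step 20.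

Key step: step 19

Remark on locants: the bicyclic core is numbered as 1,4-dihydro-1,4-epoxynaphthalene. C1 is the arylated bridgehead, C2 and C3 the alkene carbons, C4 the CH bridgehead, C5 carries the side-chain ether, C6 the methyl group, C8 the second oxygen. In this numbering the target is (1S,2R,3R,4R) with an (S)-carbinol carbon.

Remark on racemates: 14 and 15 are racemic; their SMILES show the (1S,4R) enantiomer that is carried on after step 8.

Assumption: the configuration of 16 is to be assigned by X-ray analysis of the camphanate (known configuration of the acyl part) before the material is taken on.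

## Route

Step 1
Reactants: 1 4-hydroxy-3-methylbenzaldehyde; 2 3-methylbutane-1,3-diol
Product: 3 4-(3-hydroxy-3-methylbutoxy)-3-methylbenzaldehyde
Conditions: PPh3, DIAD, THF, 0 °C → rt
Reagents that add atoms: none
Why: Mitsunobu etherification; the acidic phenol displaces the activated primary hydroxyl of the diol while the tertiary hydroxyl is inert, so the side chain is installed without protection.

Step 2
Reactants: 3 4-(3-hydroxy-3-methylbutoxy)-3-methylbenzaldehyde
Product: 5 4-(3-hydroxy-3-methylbutoxy)-3-methylphenol, via aryl formate 4 (not isolated)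
Conditions: mCPBA, NaHCO3, CH2Cl2, rt; then K2CO3 (cat.), MeOH
Reagents that add atoms: mCPBA, OOC(=O)c1cccc(Cl)c1
Why: Baeyer–Villiger oxidation of the electron-rich aldehyde proceeds with aryl migration to the formate, whose methanolysis gives the phenol para to the ether and so differentiates the two hydroquinone oxygens.

Step 3
Reactants: 5 4-(3-hydroxy-3-methylbutoxy)-3-methylphenol
Product: 6 2-bromo-4-(3-hydroxy-3-methylbutoxy)-5-methylphenol
Conditions: NBS, i-Pr2NH (cat.), CH2Cl2, 0 °C
Reagents that add atoms: N-bromosuccinimide, O=C1CCC(=O)N1Br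
Why: Amine-catalysed ortho-bromination of the phenol (electrophilic aromatic substitution) takes the open ortho position para to the methyl group, which places bromine where the aryne is to be generated.

Step 4
Reactants: 7 2-bromobenzene-1,3-diol; 8 2-(furan-2-yl)-4,4,5,5-tetramethyl-1,3,2-dioxaborolane
Product: 9 2-(furan-2-yl)benzene-1,3-diol
Conditions: Pd(OAc)2, SPhos, K3PO4, dioxane–H2O, 80 °C
Reagents that add atoms: none
Why: Suzuki–Miyaura coupling of the di-ortho-substituted bromide with the 2-furyl boronate under a bulky biarylphosphine ligand tolerates the free phenols.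

Step 5
Reactants: 6 2-bromo-4-(3-hydroxy-3-methylbutoxy)-5-methylphenol; 9 2-(furan-2-yl)benzene-1,3-diol (3 equiv)
Product: 11 di-tert-butyl(2-bromo-4-(3-hydroxy-3-methylbutoxy)-5-methylphenoxy)(2-(furan-2-yl)-3-hydroxyphenoxy)silane, via aryloxysilyl triflate 10 (not isolated)
Conditions: t-Bu2Si(OTf)2, 2,6-lutidine, CH2Cl2, −78 → 0 °C; then 9, imidazole, DMF, 40 °C
Reagents that add atoms: di-tert-butylsilyl bis(trifluoromethanesulfonate), CC(C)(C)[Si](OS(=O)(=O)C(F)(F)F)(OS(=O)(=O)C(F)(F)F)C(C)(C)C
Why: Stepwise silyl ether formation with the silylene bis(triflate) joins the two phenols through one silicon atom; excess symmetrical diol 9 ensures monosilylation and the tertiary alcohol reacts far more slowly than the phenols.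

Step 6
Reactants: 11 the bis(aryloxy)silane
Product: 12 bis(trimethylsilyl) ether of 11 (aryl OTMS and tertiary OTMS)
Conditions: TMSOTf, Et3N, CH2Cl2, −78 → 0 °C
Reagents that add atoms: trimethylsilyl triflate, C[Si](C)(C)OS(=O)(=O)C(F)(F)F
Why: Silylation masks the phenol and the tertiary alcohol so that no phenoxide or alkoxide can add to the aryne in the next step.

Step 7
Reactants: 12 the bis-TMS ether
Product: 15 racemic silylene-bridged 1-aryl-1,4-dihydro-1,4-epoxynaphthalene diol (one aryl OH and the tertiary OH free), via aryne 13 (not isolated), via bis-TMS cycloadduct 14 (not isolated)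
Conditions: LiTMP (from 2,2,6,6-tetramethylpiperidine, n-BuLi), THF (0.01 M), −78 → −20 °C; then citric acid, MeOH, 0 °C
Reagents that add atoms: none
Why: LiTMP removes the ring proton flanked by bromine and the ether oxygen and loss of LiBr gives the aryne, which the furan held by the silylene traps in an intramolecular Diels–Alder reaction (silicon-tethered aryne–furan cycloaddition); the eight-membered tether lets the arylated furan carbon bond only to the aryne carbon next to the silyloxy group, both bridgehead stereocentres arise here as a racemate, and mild acid methanolysis removes the two TMS groups.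

Step 8
Reactants: 15 the racemic diol
Product: 16 (1S,4R)-camphanate of 15 at the free aryl OH (single diastereomer)
Conditions: (1S)-(−)-camphanic chloride, Et3N, DMAP (cat.), CH2Cl2, 0 °C; separation of the two diastereomers by chromatography and crystallisation
Reagents that add atoms: (1S)-(−)-camphanic chloride, O=C(Cl)[C@@]12CC[C@@](C)(C(=O)O1)C2(C)C
Why: Acylation of the phenol with an enantiopure acid chloride gives two diastereomeric esters that are separated (classical resolution), which fixes the absolute configuration of both bridgeheads; the camphanate also protects the phenol during step 9.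

Step 9
Reactants: 16 the (1S,4R)-camphanate
Product: 17 tertiary acetate of 16
Conditions: Ac2O, Et3N, DMAP, CH2Cl2, rt
Reagents that add atoms: acetic anhydride, CC(=O)OC(C)=O
Why: DMAP-catalysed acetylation esterifies the only free hydroxyl, the tertiary alcohol, under non-acidic conditions that leave the acid-sensitive bicyclic alkene intact.

Step 10
Reactants: 17 the camphanate acetate
Product: 18 (1S,4R)-5-(3-acetoxy-3-methylbutoxy)-1-(2,6-dihydroxyphenyl)-6-methyl-1,4-dihydro-1,4-epoxynaphthalen-8-ol with O8 and one aryl oxygen bridged by di-tert-butylsilylene (other aryl OH free)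
Conditions: N2H4·H2O, THF–MeOH, 0 °C
Reagents that add atoms: none
Why: Hydrazinolysis cleaves the aryl ester (phenoxide leaving group) far faster than the hindered tertiary alkyl acetate and releases the phenol that serves as tether anchor.

Step 11
Reactants: 19 3,5-dihydroxybenzyl alcohol
Product: 20 (3,5-bis(methoxymethoxy)phenyl)methanol
Conditions: MOMCl, K2CO3, acetone, rt
Reagents that add atoms: chloromethyl methyl ether, COCCl
Why: Williamson-type O-alkylation under carbonate base protects only the phenols, since the benzylic alcohol is not deprotonated.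

Step 12
Reactants: 20 (3,5-bis(methoxymethoxy)phenyl)methanol
Product: 21 tert-butyl((3,5-bis(methoxymethoxy)benzyl)oxy)diphenylsilane
Conditions: TBDPSCl, imidazole, DMF, rt
Reagents that add atoms: tert-butyl(chloro)diphenylsilane, CC(C)(C)[Si](Cl)(c1ccccc1)c1ccccc1
Why: Silylation of the primary alcohol installs an acid-stable TBDPS ether that survives the later MOM removal and formylation.

Step 13
Reactants: 21 the TBDPS ether
Product: 23 1-(4-(((tert-butyldiphenylsilyl)oxy)methyl)-2,6-bis(methoxymethoxy)phenyl)ethan-1-one, via aryllithium 22 (not isolated)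
Conditions: n-BuLi, THF, 0 °C; then MeC(O)N(OMe)Me, −78 → 0 °C
Reagents that add atoms: N-methoxy-N-methylacetamide, CC(=O)N(C)OC
Why: Directed ortho-metalation occurs at the position between the two MOM ethers, and acylation of the aryllithium with the N-methoxy-N-methylamide stops at the ketone.

Step 14
Reactants: 23 the bis-MOM acetophenone
Product: 24 1-(4-(((tert-butyldiphenylsilyl)oxy)methyl)-2,6-dihydroxyphenyl)ethan-1-one
Conditions: TFA, CH2Cl2, 0 °C; aq. NaHCO3
Reagents that add atoms: none
Why: Acidolysis removes the MOM acetals, assisted by the ortho carbonyl, while the TBDPS ether is stable to TFA.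

Step 15
Reactants: 24 the 2,6-dihydroxyacetophenone
Product: 25 7-(((tert-butyldiphenylsilyl)oxy)methyl)-5-hydroxy-4-oxo-4H-chromene-3-carbaldehyde
Conditions: POCl3, DMF, 0 → 50 °C; then aq. NaOAc
Reagents that add atoms: N,N-dimethylformamide, CN(C)C=O; water, O
Why: Vilsmeier–Haack double formylation of the methyl ketone and cyclisation of one phenol onto the aminomethylene carbon build the 3-formylchromone; the two phenols are equivalent by symmetry, so only one regioisomer can form.

Step 16
Reactants: 25 the 5-hydroxy-3-formylchromone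
Product: 26 5-((tert-butyldimethylsilyl)oxy)-7-(((tert-butyldiphenylsilyl)oxy)methyl)-4-oxo-4H-chromene-3-carbaldehyde
Conditions: TBSOTf, 2,6-lutidine, CH2Cl2, 0 °C
Reagents that add atoms: tert-butyldimethylsilyl triflate, CC(C)(C)[Si](C)(C)OS(=O)(=O)C(F)(F)F
Why: Silylation with the silyl triflate overcomes the hydrogen bond of the peri hydroxyl to the C4 carbonyl.

Step 17
Reactants: 26 the silylated aldehyde
Product: 27 5-((tert-butyldimethylsilyl)oxy)-7-(((tert-butyldiphenylsilyl)oxy)methyl)-4-oxo-4H-chromene-3-carboxylic acid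
Conditions: NaClO2, NaH2PO4, 2-methyl-2-butene, t-BuOH–H2O, rt
Reagents that add atoms: sodium chlorite, [Na+].[O-]Cl=O
Why: Pinnick oxidation converts the aldehyde to the acid under buffered conditions with a chlorine scavenger, without touching the enone or the silyl ethers.

Step 18
Reactants: 27 the chromone-3-carboxylic acid; 18 the (1S,4R)-phenol
Product: 29 aryl ester of 27 with the free aryl OH of 18, via acid chloride 28 (not isolated)
Conditions: 1-chloro-N,N,2-trimethylprop-1-en-1-amine, CH2Cl2, 0 °C → rt; then 18, Et3N, DMAP (cat.), 0 °C → rt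
Reagents that add atoms: none
Why: The acid chloride formed under neutral conditions acylates the hindered phenol under DMAP catalysis (esterification); the tertiary acetate and the silyl ethers are inert.

Step 19
Reactants: 29 the aryl ester
Product: 30 (1S,2R,3R,4R)-pentacyclic dione: the epoxytetrahydronaphthalene core exo-fused across C2–C3 to a cyclopenta[b]chromene-1,9-dione (chromone C2 on C2 and the five-ring ketone carbon on C3), with the aryl OH free again
Conditions: Pd2(dba)3 (5 mol %), IPr (1,3-bis(2,6-diisopropylphenyl)imidazol-2-ylidene, 12 mol %), CsOPiv (20 mol %), toluene, 90 °C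
Reagents that add atoms: none
Why: Proposed new method: Pd(0)–NHC, pre-coordinated to the strained alkene, inserts into the C(acyl)–O bond of the aryl ester (closest known: Pd–NHC coupling of aryl esters and intramolecular alkene carboacylation by C(acyl)–O or C(acyl)–N activation) to give an acyl–Pd–aryloxide whose aryloxide holds palladium over the exo face of C2. syn-Acylpalladation of the C2=C3 bond then puts the acyl carbon on C3 and Pd on C2 inside a six-membered Pd–O chelate that leaves no free site for β-oxygen elimination of the bridge. The aryloxide acts as internal base for concerted metalation–deprotonation of the chromone C2–H next to the new ketone, and C(sp3)–C(sp2) reductive elimination from the resulting six-membered palladacycle closes the cyclopentene ring (model: the alkyl-Pd/aryl C–H step of Catellani-type norbornene chemistry), so the ring closes by reductive elimination and not by a 5-endo attack on a π bond. Both new stereocentres (C2 and C3) are set by syn addition to the exo face and are thus relayed from the bridgeheads; the cis ring fusion is enforced. The regioselectivity needed (chromone C2 to the carbon next to the arylated bridgehead) is secured twice, by the ester tether, which the silylene bridge to O8 locks over the exo face of C2, and by the preference of the acyl group for the less hindered alkene carbon. Decarbonylation and C–O reductive elimination (oxyacylation) must be outrun, which chelation of the acyl-Pd by the C4 carbonyl and the moderate temperature should favour; the phenol set free is the free phenol of the target, so the tether leaves no trace.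

Step 20
Reactants: 30 the pentacyclic dione
Product: 31 tertiary (S)-carbinol: 1-methoxyvinyl adduct at the five-ring ketone of 30 (OH syn to the oxygen bridge)
Conditions: CH2=C(OMe)Li (methyl vinyl ether, t-BuLi, THF, −78 → 0 °C), CeCl3, THF, −78 °C (3 equiv; one is consumed by the phenol)
Reagents that add atoms: methyl vinyl ether, COC=C
Why: 1,2-Addition of the weakly basic organocerium reagent (acyl anion equivalent) to the more electrophilic five-ring ketone occurs from the convex face, anti to the oxygen bridge, so the hydroxyl ends up syn to the bridge as required; the pyrone carbonyl and the hindered acetate react more slowly.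

Step 21
Reactants: 31 the 1-methoxyvinyl carbinol
Product: 32 silyl-protected Aspergichromone B (methyl (S)-α-hydroxy ester; silylene bridge, 5-OTBS and 7-CH2OTBDPS in place)
Conditions: O3, CH2Cl2–MeOH, −78 °C; then Me2S
Reagents that add atoms: ozone, [O-][O+]=O
Why: Ozonolysis of the enol ether C=C is much faster than attack on the arenes or the tetrasubstituted chromone double bond and unmasks the methyl ester directly.

Step 22
Reactants: 32 silyl-protected Aspergichromone B
Product: 33 Aspergichromone B
Conditions: HF·pyridine, pyridine, THF, 0 °C → rt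
Reagents that add atoms: none
Why: Fluoride-mediated desilylation cleaves all Si–O bonds (silylene, TBS, TBDPS) under buffered conditions that spare the tertiary acetate, the methyl ester and the acid-sensitive bridged benzylic ether.

## Compound list

1 | 4-hydroxy-3-methylbenzaldehyde | Cc1cc(C=O)ccc1O | starting material
2 | 3-methylbutane-1,3-diol | CC(C)(O)CCO | starting material
3 | 4-(3-hydroxy-3-methylbutoxy)-3-methylbenzaldehyde | Cc1cc(C=O)ccc1OCCC(C)(C)O | intermediate
4 | 4-(3-hydroxy-3-methylbutoxy)-3-methylphenyl formate | Cc1cc(OC=O)ccc1OCCC(C)(C)O | intermediate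
5 | 4-(3-hydroxy-3-methylbutoxy)-3-methylphenol | Cc1cc(O)ccc1OCCC(C)(C)O | intermediate
6 | 2-bromo-4-(3-hydroxy-3-methylbutoxy)-5-methylphenol | Cc1cc(O)c(Br)cc1OCCC(C)(C)O | intermediate
7 | 2-bromobenzene-1,3-diol | Oc1cccc(O)c1Br | starting material
8 | 2-(furan-2-yl)-4,4,5,5-tetramethyl-1,3,2-dioxaborolane | CC1(C)OB(OC1(C)C)c1ccco1 | starting material
9 | 2-(furan-2-yl)benzene-1,3-diol | Oc1cccc(O)c1-c1ccco1 | intermediate
10 | (2-bromo-4-(3-hydroxy-3-methylbutoxy)-5-methylphenoxy)di-tert-butylsilyl triflate | Cc1cc(O[Si](OS(=O)(=O)C(F)(F)F)(C(C)(C)C)C(C)(C)C)c(Br)cc1OCCC(C)(C)O | intermediate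
11 | di-tert-butyl(2-bromo-4-(3-hydroxy-3-methylbutoxy)-5-methylphenoxy)(2-(furan-2-yl)-3-hydroxyphenoxy)silane | Cc1cc(O[Si](Oc2cccc(O)c2-c2ccco2)(C(C)(C)C)C(C)(C)C)c(Br)cc1OCCC(C)(C)O | intermediate
12 | bis(trimethylsilyl) ether of 11 (aryl OTMS, tertiary OTMS) | Cc1cc(O[Si](Oc2cccc(O[Si](C)(C)C)c2-c2ccco2)(C(C)(C)C)C(C)(C)C)c(Br)cc1OCCC(C)(C)O[Si](C)(C)C | intermediate
13 | aryne from 12 (triple bond between the former C–Br carbon and the carbon next to the side-chain ether) | CC1=C(OCCC(C)(C)O[Si](C)(C)C)C#CC(O[Si](Oc2cccc(O[Si](C)(C)C)c2-c2ccco2)(C(C)(C)C)C(C)(C)C)=C1 | intermediate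
14 | racemic bis-TMS cycloadduct: 1-aryl-1,4-dihydro-1,4-epoxynaphthalene with O8 and one aryl oxygen bridged by di-tert-butylsilylene, other aryl O and tertiary O as TMS ethers ((1S,4R) enantiomer drawn) | C1=C[C@H]2O[C@]1(c3c(O[Si](C)(C)C)cccc3O[Si](C(C)(C)C)(C(C)(C)C)O4)c1c4cc(C)c(OCCC(C)(C)O[Si](C)(C)C)c12 | intermediate
15 | racemic 1-(2,6-dihydroxyphenyl)-5-(3-hydroxy-3-methylbutoxy)-6-methyl-1,4-dihydro-1,4-epoxynaphthalen-8-ol with O8 and one aryl oxygen bridged by di-tert-butylsilylene ((1S,4R) enantiomer drawn) | C1=C[C@H]2O[C@]1(c3c(O)cccc3O[Si](C(C)(C)C)(C(C)(C)C)O4)c1c4cc(C)c(OCCC(C)(C)O)c12 | intermediate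
16 | (1S,4R)-15 esterified at the free aryl OH with (1S,4R)-camphanic acid | C1=C[C@H]2O[C@]1(c3c(OC(=O)[C@@]56CC[C@@](C)(C(=O)O5)C6(C)C)cccc3O[Si](C(C)(C)C)(C(C)(C)C)O4)c1c4cc(C)c(OCCC(C)(C)O)c12 | intermediate
17 | tertiary acetate of 16 | C1=C[C@H]2O[C@]1(c3c(OC(=O)[C@@]56CC[C@@](C)(C(=O)O5)C6(C)C)cccc3O[Si](C(C)(C)C)(C(C)(C)C)O4)c1c4cc(C)c(OCCC(C)(C)OC(C)=O)c12 | intermediate
18 | (1S,4R)-5-(3-acetoxy-3-methylbutoxy)-1-(2,6-dihydroxyphenyl)-6-methyl-1,4-dihydro-1,4-epoxynaphthalen-8-ol with O8 and one aryl oxygen bridged by di-tert-butylsilylene, other aryl OH free | C1=C[C@H]2O[C@]1(c3c(O)cccc3O[Si](C(C)(C)C)(C(C)(C)C)O4)c1c4cc(C)c(OCCC(C)(C)OC(C)=O)c12 | intermediate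
19 | 3,5-dihydroxybenzyl alcohol | OCc1cc(O)cc(O)c1 | starting material
20 | (3,5-bis(methoxymethoxy)phenyl)methanol | OCc1cc(OCOC)cc(OCOC)c1 | intermediate
21 | tert-butyl((3,5-bis(methoxymethoxy)benzyl)oxy)diphenylsilane | COCOc1cc(CO[Si](c2ccccc2)(c2ccccc2)C(C)(C)C)cc(OCOC)c1 | intermediate
22 | aryllithium of 21, lithiated between the two MOM ethers | [Li]c1c(OCOC)cc(CO[Si](c2ccccc2)(c2ccccc2)C(C)(C)C)cc1OCOC | intermediate
23 | 1-(4-(((tert-butyldiphenylsilyl)oxy)methyl)-2,6-bis(methoxymethoxy)phenyl)ethan-1-one | CC(=O)c1c(OCOC)cc(CO[Si](c2ccccc2)(c2ccccc2)C(C)(C)C)cc1OCOC | intermediate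
24 | 1-(4-(((tert-butyldiphenylsilyl)oxy)methyl)-2,6-dihydroxyphenyl)ethan-1-one | CC(=O)c1c(O)cc(CO[Si](c2ccccc2)(c2ccccc2)C(C)(C)C)cc1O | intermediate
25 | 7-(((tert-butyldiphenylsilyl)oxy)methyl)-5-hydroxy-4-oxo-4H-chromene-3-carbaldehyde | O=Cc1coc2cc(CO[Si](c3ccccc3)(c3ccccc3)C(C)(C)C)cc(O)c2c1=O | intermediate
26 | 5-((tert-butyldimethylsilyl)oxy)-7-(((tert-butyldiphenylsilyl)oxy)methyl)-4-oxo-4H-chromene-3-carbaldehyde | O=Cc1coc2cc(CO[Si](c3ccccc3)(c3ccccc3)C(C)(C)C)cc(O[Si](C)(C)C(C)(C)C)c2c1=O | intermediate
27 | 5-((tert-butyldimethylsilyl)oxy)-7-(((tert-butyldiphenylsilyl)oxy)methyl)-4-oxo-4H-chromene-3-carboxylic acid | OC(=O)c1coc2cc(CO[Si](c3ccccc3)(c3ccccc3)C(C)(C)C)cc(O[Si](C)(C)C(C)(C)C)c2c1=O | intermediate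
28 | acid chloride of 27 | ClC(=O)c1coc2cc(CO[Si](c3ccccc3)(c3ccccc3)C(C)(C)C)cc(O[Si](C)(C)C(C)(C)C)c2c1=O | intermediate
29 | aryl ester: free aryl oxygen of 18 acylated by the chromone-3-carbonyl group of 27; (1S,4R) | C1=C[C@H]2O[C@]1(c3c(OC(=O)c5coc6cc(CO[Si](c7ccccc7)(c7ccccc7)C(C)(C)C)cc(O[Si](C)(C)C(C)(C)C)c6c5=O)cccc3O[Si](C(C)(C)C)(C(C)(C)C)O4)c1c4cc(C)c(OCCC(C)(C)OC(C)=O)c12 | intermediate
30 | (1S,2R,3R,4R)-pentacyclic dione: epoxytetrahydronaphthalene core exo-fused across C2–C3 to a cyclopenta[b]chromene-1,9-dione (chromone C2 on C2, ring ketone carbon on C3, both new C–H endo); 5-OTBS and 7-CH2OTBDPS on the chromone; silylene bridge, free aryl OH and tertiary acetate as in 18 | O=C1c2c(oc3cc(CO[Si](c4ccccc4)(c4ccccc4)C(C)(C)C)cc(O[Si](C)(C)C(C)(C)C)c3c2=O)[C@H]2[C@@H]1[C@H]1O[C@]2(c3c(O)cccc3O[Si](C(C)(C)C)(C(C)(C)C)O4)c2c4cc(C)c(OCCC(C)(C)OC(C)=O)c21 | intermediate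
31 | (S)-carbinol from 30: 1-methoxyvinyl group on the convex face of the former ring ketone, OH syn to the oxygen bridge | C=C(OC)[C@@]1(O)c2c(oc3cc(CO[Si](c4ccccc4)(c4ccccc4)C(C)(C)C)cc(O[Si](C)(C)C(C)(C)C)c3c2=O)[C@H]2[C@@H]1[C@H]1O[C@]2(c3c(O)cccc3O[Si](C(C)(C)C)(C(C)(C)C)O4)c2c4cc(C)c(OCCC(C)(C)OC(C)=O)c21 | intermediate
32 | silyl-protected Aspergichromone B: methyl (S)-α-hydroxy ester with silylene bridge, 5-OTBS and 7-CH2OTBDPS | COC(=O)[C@@]1(O)c2c(oc3cc(CO[Si](c4ccccc4)(c4ccccc4)C(C)(C)C)cc(O[Si](C)(C)C(C)(C)C)c3c2=O)[C@H]2[C@@H]1[C@H]1O[C@]2(c3c(O)cccc3O[Si](C(C)(C)C)(C(C)(C)C)O4)c2c4cc(C)c(OCCC(C)(C)OC(C)=O)c21 | intermediate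
33 | Aspergichromone B | COC(=O)[C@@]1(O)c2c(oc3cc(CO)cc(O)c3c2=O)[C@H]2[C@@H]1[C@H]1O[C@]2(c2c(O)cccc2O)c2c(O)cc(C)c(OCCC(C)(C)OC(C)=O)c21 | target

## Step count and risks

Total step count: 22. Longest linear sequence: 14 (steps 1–3, 5–10, 18–22).

**Step 19 (key step, proposed new method).** What may go wrong: decarbonylation of the acyl-palladium species, C–O reductive elimination (oxyacylation of the alkene) or β-oxygen elimination that opens the bridge, each instead of C–H palladation and C–C bond formation. Fallback with known reaction types, setting out from aldehyde 26 and alkene 18 and returning at 30: 26 is converted with NH2OH·HCl and NaOAc in EtOH at 0 °C into the (E)-oxime F1, which NCS in DMF chlorinates to the hydroximoyl chloride F2. Slow addition of Et3N to F2 in the presence of 18 generates the nitrile oxide F3, which adds to the exo face of the strained alkene in a 1,3-dipolar cycloaddition, its bulky carbon terminus going to C3 and its oxygen to C2, to give the isoxazoline F4. Reductive N–O cleavage with Mo(CO)6 in MeCN–H2O gives the β-hydroxy ketone F5, and dehydration with DCC and catalytic CuCl gives the 3-acyl-1,4-dihydro-1,4-epoxynaphthalene enone F6. Irradiation of F6 at 350 nm in MeCN (photo-Nazarov cyclisation of an aryl vinyl ketone, neutral conditions) forms the C2–chromone C2 bond on the exo face, and the hydrogen shift that restores the chromone gives 30.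

**Step 20.** What may go wrong: enolisation of the ketone, delivery of the nucleophile from the concave face after coordination of the metal to the bridging oxygen, or attack on the tertiary acetate. Fallback from 30 back to 32: tris(methylthio)methyllithium (from tris(methylthio)methane and n-BuLi, THF, −78 °C), a bulky and weakly basic carboxyl anion equivalent that does not chelate, should add from the convex face to give the orthothioester carbinol F7. Mercury(II)-assisted methanolysis (HgCl2, HgO, MeOH–H2O) then gives the methyl ester 32 without ozone.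

**Step 8.** What may go wrong: too little chromatographic or crystallisation discrimination between the two diastereomeric camphanates. Fallback from racemic 15 back to 16: preparative supercritical-fluid chromatography of 15 on a chiral stationary phase gives the single (1S,4R) enantiomer F8, which is acylated with camphanic chloride as in step 8, now only as protection, to give 16.

Further compounds
F1 | step 19 | (E)-oxime of aldehyde 26 | O/N=C/c1coc2cc(CO[Si](c3ccccc3)(c3ccccc3)C(C)(C)C)cc(O[Si](C)(C)C(C)(C)C)c2c1=O
F2 | step 19 | (Z)-hydroximoyl chloride from F1 | O/N=C(\Cl)c1coc2cc(CO[Si](c3ccccc3)(c3ccccc3)C(C)(C)C)cc(O[Si](C)(C)C(C)(C)C)c2c1=O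
F3 | step 19 | chromone-3-carbonitrile oxide from F2 | [O-][N+]#Cc1coc2cc(CO[Si](c3ccccc3)(c3ccccc3)C(C)(C)C)cc(O[Si](C)(C)C(C)(C)C)c2c1=O
F4 | step 19 | exo-isoxazoline of 18 (O on C2, chromonyl-bearing carbon on C3) | CC(C)(C)[Si](C)(C)Oc1cc(CO[Si](c2ccccc2)(c2ccccc2)C(C)(C)C)cc2occ(C3=NO[C@H]4[C@@H]3[C@H]3O[C@]4(c5c(O)cccc5O[Si](C(C)(C)C)(C(C)(C)C)O6)c4c6cc(C)c(OCCC(C)(C)OC(C)=O)c43)c(=O)c12
F5 | step 19 | β-hydroxy ketone (exo-OH on C2, exo-chromon-3-ylcarbonyl on C3) | O[C@H]1[C@@H](C(=O)c2coc3cc(CO[Si](c4ccccc4)(c4ccccc4)C(C)(C)C)cc(O[Si](C)(C)C(C)(C)C)c3c2=O)[C@H]2O[C@]1(c3c(O)cccc3O[Si](C(C)(C)C)(C(C)(C)C)O4)c1c4cc(C)c(OCCC(C)(C)OC(C)=O)c12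
F6 | step 19 | enone: 18 carrying the chromon-3-ylcarbonyl group on alkene carbon C3 | C1=C(C(=O)c2coc3cc(CO[Si](c4ccccc4)(c4ccccc4)C(C)(C)C)cc(O[Si](C)(C)C(C)(C)C)c3c2=O)[C@H]2O[C@]1(c3c(O)cccc3O[Si](C(C)(C)C)(C(C)(C)C)O4)c1c4cc(C)c(OCCC(C)(C)OC(C)=O)c12
F7 | step 20 | (S)-carbinol from 30 with a tris(methylthio)methyl group on the convex face | CSC(SC)(SC)[C@@]1(O)c2c(oc3cc(CO[Si](c4ccccc4)(c4ccccc4)C(C)(C)C)cc(O[Si](C)(C)C(C)(C)C)c3c2=O)[C@H]2[C@@H]1[C@H]1O[C@]2(c3c(O)cccc3O[Si](C(C)(C)C)(C(C)(C)C)O4)c2c4cc(C)c(OCCC(C)(C)OC(C)=O)c21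
F8 | step 8 | (1S,4R) enantiomer of 15, single enantiomer | C1=C[C@H]2O[C@]1(c3c(O)cccc3O[Si](C(C)(C)C)(C(C)(C)C)O4)c1c4cc(C)c(OCCC(C)(C)O)c12
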